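# Proposed total synthesis of 7-hydroxy-2-(4-hydroxyphenyl)-3,5,6,8-tetramethoxy-4H-chromen-4-one (19)

## The problem

Compound 19 is a flat, achiral flavone (flavone numbering; ring A = C4a–C8a, ring C = the pyranone, ring B = the 2-aryl group), so there is no stereochemistry to control and the whole task is regiochemical. Ring A is fully substituted: methoxy groups at C5, C6 and C8, a free hydroxyl at C7, the ring oxygen O1 on C8a and the C4 carbonyl on C4a. Ring C carries a 3-methoxy group and ring B a 4'-hydroxyl. A synthesis must place the acyl carbon and O1 on the correct pair of neighbouring carbons of a tetra-oxygenated benzene, where electrophilic acylation has no reliable bias, and it must keep the C7 oxygen distinguishable from its three methylated neighbours to the end. The sensitive points are the peri C5 methyl ether (chelated to the C4 carbonyl and therefore the first to be cleaved by Lewis acids), the pyranone C2 (opened by hard nucleophiles), and the electron-rich ring A with its hydroquinone-type precursors (easily oxidised). The two phenols therefore have to be unmasked under neutral conditions that leave four methyl ethers untouched. The enabling feature is that C8a (bearing O1) and C4a (bearing C4) are adjacent, with the C5 methoxy group beside C4a. This is the pattern formed when a 3-alkoxyaryne accepts an oxygen nucleophile at the terminus remote from the alkoxy group and an acyl group at the terminus next to it. That polarisation requires the other flank, C8, to be C–H during the key step, so the C8 methoxy group must be added afterwards, on what is then the only free carbon of ring A.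

## Retrosynthesis

**19 from 18.** The two O–benzyl bonds at C7 and C4' are cut last. Benzyl is preferred to silyl (the key step uses fluoride), to acetal groups (acid would endanger the enol ether of the chalcone) and to methyl (a Lewis acid would strip C5 first). It survives fluoride, hot DMSO, electrophilic bromine and methoxide, and both phenols are released in one neutral operation. Precursor 18 has no acidic proton left. The forward step must cleave two benzyl ethers without reducing the C2=C3 bond.

**18 from 16 through 17.** The C8–OMe bond is cut, then the C8–Br bond. Carrying the C8 oxygen from the start would need a hexasubstituted aryne precursor whose two aryne carbons are both flanked by alkoxy groups, which would remove the electronic bias on which the key step depends. In 16, C8 is the only unsubstituted carbon of ring A, so halogenation has no choice on that ring. The forward steps must prefer ring A over ring B in the bromination and must substitute bromide by methoxide without opening the pyranone.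

**16 from 15.** The O1–C2 bond of ring C is cut, giving 2'-hydroxy-α-methoxychalcone 15. The alternative of forming C2–C3 late on a 2-hydroxyaryl ketone would require a separate introduction of the 3-methoxy group. In 15, C2, C3, the 3-methoxy group and ring B are already one unit. The forward reaction must close in the 6-endo sense and oxidise, without drifting to the 5-exo aurone.

**15 from 9 and 13 (key disconnection).** The C8a–O1 and C4a–C4 bonds are cut together, leading to ortho-silylaryl triflate 9 (through aryne 14) and α-methoxycinnamic acid 13. Acylation of a free phenol (Friedel–Crafts or Fries) would have to choose between two non-equivalent ortho positions with nothing to direct it. In the aryne route the choice is made by the methoxy group beside one aryne carbon and the C–H beside the other. A pentasubstituted aryl ketone is reduced to a tetrasubstituted benzene and a three-carbon acid, each made in a few steps. The forward reaction must deliver the carboxylate oxygen to the terminus remote from the methoxy group and complete the acyl shift before the aryl anion is protonated.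

**13 from 10 and 11.** The Cα=Cβ bond of the acid (the future C2–C3 bond) is cut to the commercial aldehyde 10 and ester 11; the methyl ester 12 is saponified in the same flask. The base-mediated condensation gives the thermodynamically preferred (Z) geometry, which is irrelevant for the target because it disappears in ring C.

**9 from 1 through 5, 4, 3 and 2.** The C–Si and O–S bonds of 9 go back to ortho-bromophenol 5 by the silylation, retro-Brook and triflation sequence. The C–Br bond goes back to mono-benzyl ether 4, and the O–benzyl bond to the symmetric hydroquinone 3. Hydroquinone 3 comes from quinone 2, which is made by para-oxidation of commercial phenol 1. The symmetry of 3 means the mono-benzylation cannot give a wrong regioisomer. In 4 the free hydroxyl then directs bromination to its only open ortho carbon, which fixes the C6 methoxy and C7 benzyloxy positions of the flavone unambiguously.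

## Roads not taken

**Alternative 1:** Ring A would be built onto a preformed pyranone by a squarate ring expansion, cutting C8–C8a and C4a–C5.
- Forward step: cyclobutenone A1 (the 1,2-adduct of a C3-metallated 6-aryl-5-methoxypyran-4-one to a squaric diester) is heated in a high-boiling aromatic solvent. 4π ring opening gives a vinylketene, 6π closure onto the pyranone C=C bond follows, and tautomerisation delivers hydroquinone A2 with all four ring-A oxygens in place.
- Merits: this route is better than the chosen plan in one respect. The C8 oxygen arrives with the ring, so no late bromination and methoxylation are needed, and the key step is neutral and thermal.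
- Weak points: a symmetrical squarate puts the same group on C6 and C7, whereas the target needs methoxy at C6 and hydroxyl at C7. An unsymmetrical squarate would raise the question of which carbonyl the pyranyl metal attacks. A2 is an oxidation-prone para-hydroquinone whose chelated C5 hydroxyl methylates reluctantly. The metallated pyranone needs a halogenated pyranone and low-temperature exchange next to an electrophilic carbonyl.
- Comparison: the chosen plan pays two steps for C8, but it fixes the C6/C7 distinction in 4 by a simple mono-benzylation and reaches the ring-A pattern from a commercial phenol.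

**Alternative 2:** Ring C would be closed by a three-component carbonylative annulation, cutting C4a–C4, C4–C3 and O1–C2.
- Forward step: iodophenol A3, carbon monoxide A4 and aryl alkyne A5 combine under a phosphine-ligated divalent palladium catalyst in a secondary amine to give flavone A6.
- Merits: it is at least as convergent as the chosen plan, forms three bonds and a ring in one operation, and again brings the C8 methoxy group in from the start.
- Weak points: A3 is a hexasubstituted benzene with four differentiated oxygens and an iodide, which is considerably harder to make regioselectively than 9. Its iodide is flanked on both sides and sits on a very electron-rich ring, so oxidative addition and carbon monoxide insertion would be slow and 5-exo closure to the aurone competes. A6 has C3–H, so the 3-methoxy group would need a later C3 oxidation and methylation on a benzyl-protected, base-sensitive flavone.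
- Comparison: the chosen plan carries the 3-methoxy group in acid 13 at no cost and needs only a tetrasubstituted arene. It concedes the built-in C8 oxygen.

**Alternative 3:** Ring A would be formed from an acyclic chain on a kojic-acid-type pyranone by a biomimetic Claisen condensation, cutting C4a–C5.
- Forward step: base converts keto ester A7 into its extended dienolate, which attacks the methyl ester through the pyranone carbon that becomes C4a. Loss of methoxide and enolisation give the aromatic ring of A8.
- Merits: no aromatic substitution chemistry is needed, all ring-A oxygens come from the chain, and only one benzyl group is used. In concept it is the most economical of the four routes.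
- Weak points: A7 is a 1,3-dicarbonyl chain with two α-methoxy methines and several enolisation sites, so O-acylation, aldol closure onto other carbonyls and retro-Claisen cleavage all compete, and its assembly on the pyranone takes several steps. A8 has free hydroxyls at C5 and C7, the reverse of what the target needs. The more reactive C7 hydroxyl would have to be protected, the chelated C5 hydroxyl methylated under forcing conditions and the protection removed, which is three further steps.
- Comparison: the chosen plan sets the methylation pattern before the key step and relies on a reaction class with direct precedent. It concedes the late C8 functionalisation that alternative 3 avoids.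

Key step: step 7

## Route

Step 1
Reactants: 1 2,3-dimethoxyphenol
Product: 2 2,3-dimethoxy-1,4-benzoquinone
Conditions: (KO3S)2NO (Fremy's salt), KH2PO4, H2O/acetone, 0 °C to rt
Reagents that add atoms: potassium nitrosodisulfonate (KO3S)2NO, [K+].[K+].[O]N(S(=O)(=O)[O-])S(=O)(=O)[O-]
Why: Teuber oxidation: the phenoxyl radical is trapped by a second equivalent of the nitroxyl at the free para position and the adduct collapses to the para-quinone; the ortho position next to the hydroxyl is blocked by methoxy on one side, which favours the 1,4-quinone.

Step 2
Reactants: 2 2,3-dimethoxy-1,4-benzoquinone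
Product: 3 2,3-dimethoxybenzene-1,4-diol
Conditions: Na2S2O4, H2O/EtOAc, rt
Reagents that add atoms: none
Why: Dithionite reduction of a benzoquinone to its hydroquinone is fast in a two-phase system; the air-sensitive diol is to be used directly.

Step 3
Reactants: 3 2,3-dimethoxybenzene-1,4-diol
Product: 4 4-(benzyloxy)-2,3-dimethoxyphenol
Conditions: BnBr (1 equiv), K2CO3 (1 equiv), degassed acetone, reflux
Reagents that add atoms: benzyl bromide, BrCc1ccccc1
Why: Williamson etherification; the two hydroxyls of 3 are equivalent by symmetry, so only one mono-ether can form, and limiting halide and base should keep the bis-ether minor; the step is statistical by nature and recovered 3 is recycled.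

Step 4
Reactants: 4 4-(benzyloxy)-2,3-dimethoxyphenol
Product: 5 4-(benzyloxy)-6-bromo-2,3-dimethoxyphenol
Conditions: NBS (1 equiv), i-Pr2NH (cat.), CH2Cl2, −78 to 0 °C
Reagents that add atoms: N-bromosuccinimide, O=C1CCC(=O)N1Br
Why: Electrophilic aromatic bromination; the free hydroxyl is the strongest in-plane donor and, with its para position blocked, directs to its single open ortho carbon, as in the ortho-bromination of 4-alkoxyphenols; the amine-catalysed NBS protocol reinforces ortho delivery.

Step 5
Reactants: 5 4-(benzyloxy)-6-bromo-2,3-dimethoxyphenol
Product: 9 4-(benzyloxy)-2,3-dimethoxy-6-(trimethylsilyl)phenyl trifluoromethanesulfonate, via aryl trimethylsilyl ether 6 (not isolated), via aryllithium 7 (not isolated), via lithium silylphenoxide 8 (not isolated)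
Conditions: (Me3Si)2NH, THF, 65 °C, then concentrate; n-BuLi, THF, −78 °C; Tf2O, −78 °C to rt
Reagents that add atoms: hexamethyldisilazane, C[Si](C)(C)N[Si](C)(C)C; trifluoromethanesulfonic anhydride, O=S(=O)(OS(=O)(=O)C(F)(F)F)C(F)(F)F
Why: Standard one-flask route to ortho-silylaryl triflates: O-silylation, bromine–lithium exchange, 1,3-O-to-C silyl shift (retro-Brook rearrangement) driven by formation of the phenoxide, and O-triflation; exchange at −78 °C should outrun deprotonation of the benzylic ether.

Step 6
Reactants: 10 4-(benzyloxy)benzaldehyde; 11 methyl methoxyacetate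
Product: 13 (Z)-3-[4-(benzyloxy)phenyl]-2-methoxyprop-2-enoic acid, via methyl ester 12 (not isolated)
Conditions: NaOMe, MeOH, reflux; then aq. NaOH, reflux; HCl to pH 2
Reagents that add atoms: sodium hydroxide (aqueous), [Na+].[OH-]
Why: Claisen-type aldol condensation of the ester enolate with a non-enolisable aldehyde, then E1cB loss of water, should give the thermodynamically favoured (Z)-enoate (aryl trans to the carboxyl), which is saponified in the same flask; the alkene geometry is of no consequence because it is absorbed into ring C in step 8.

Step 7
Reactants: 9 4-(benzyloxy)-2,3-dimethoxy-6-(trimethylsilyl)phenyl trifluoromethanesulfonate; 13 (Z)-3-[4-(benzyloxy)phenyl]-2-methoxyprop-2-enoic acid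
Product: 15 (Z)-1-[4-(benzyloxy)-6-hydroxy-2,3-dimethoxyphenyl]-3-[4-(benzyloxy)phenyl]-2-methoxyprop-2-en-1-one, via aryne 14 (not isolated)
Conditions: CsF (4 equiv), THF, 125 °C, sealed tube; 9 in moderate excess
Reagents that add atoms: none
Why: Fluoride attacks silicon in 9 and triflate departs, giving aryne 14 with its triple bond between the future C4a and C8a. The caesium carboxylate of 13 adds through oxygen to the terminus remote from the flanking methoxy group (future C8a), because this places the developing aryl anion on the carbon next to the inductively withdrawing C–OMe bond; the C6 methoxy group, meta to that carbon, reinforces the bias and the C7 benzyloxy group, meta to the other terminus, opposes it only weakly. The aryl anion then attacks its own ester carbonyl in a 4-exo-trig manner (an anionic ortho-Fries-type acyl shift) and the strained four-membered alkoxide opens by C–O cleavage to the phenoxide of the ortho-hydroxyaryl ketone, forming C8a–O1 and C4a–C4 in one operation. The closest known reaction type is the formal insertion of arynes into the C–O bond of carboxylic acids, which is documented for cinnamic-type acids. No ring persists in 15 and no stereocentre is created; the (Z) geometry of 13 is carried over. The selectivity required is regiochemical and is secured by the substrate itself, through the methoxy group beside one aryne carbon and the C–H beside the other. Hot THF with excess fluoride favours the intramolecular acyl transfer over proton capture by the aryl anion. Any material that closes further by oxa-Michael addition of the new phenoxide converges with 15 in step 8.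

Step 8
Reactants: 15 (Z)-1-[4-(benzyloxy)-6-hydroxy-2,3-dimethoxyphenyl]-3-[4-(benzyloxy)phenyl]-2-methoxyprop-2-en-1-one
Product: 16 7-(benzyloxy)-2-[4-(benzyloxy)phenyl]-3,5,6-trimethoxy-4H-chromen-4-one
Conditions: I2 (10 mol%), DMSO, 120 °C
Reagents that add atoms: none
Why: Iodine/DMSO oxidative cyclisation of a 2'-hydroxychalcone: 6-endo closure of the phenol onto the enone (O1–C2), iodination at C3 and loss of HI give the pyranone, with DMSO reoxidising iodide so that iodine stays catalytic; the α-methoxy group becomes the C3 methoxy group and benzyl ethers tolerate the conditions.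

Step 9
Reactants: 16 7-(benzyloxy)-2-[4-(benzyloxy)phenyl]-3,5,6-trimethoxy-4H-chromen-4-one
Product: 17 7-(benzyloxy)-2-[4-(benzyloxy)phenyl]-8-bromo-3,5,6-trimethoxy-4H-chromen-4-one
Conditions: NBS, DMF, 0 °C to rt
Reagents that add atoms: N-bromosuccinimide, O=C1CCC(=O)N1Br
Why: Electrophilic aromatic bromination; C8 is the only free carbon of ring A, ortho to the C7 benzyloxy group and O1 and para to the C5 methoxy group, whereas the ring B carbons ortho to benzyloxy are deactivated by conjugation with the pyranone, as in the C8 halogenation of 5,6,7-trialkoxyflavones.

Step 10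
Reactants: 17 7-(benzyloxy)-2-[4-(benzyloxy)phenyl]-8-bromo-3,5,6-trimethoxy-4H-chromen-4-one
Product: 18 7-(benzyloxy)-2-[4-(benzyloxy)phenyl]-3,5,6,8-tetramethoxy-4H-chromen-4-one
Conditions: NaOMe, CuBr, MeOH/DMF, 110 °C
Reagents that add atoms: sodium methoxide, [Na+].[O-]C
Why: Copper-mediated Ullmann-type methoxylation of an aryl bromide, the established way of converting 8-bromoflavones into 8-methoxyflavones; benzyl and methyl ethers are inert to these conditions.

Step 11
Reactants: 18 7-(benzyloxy)-2-[4-(benzyloxy)phenyl]-3,5,6,8-tetramethoxy-4H-chromen-4-one
Product: 19 7-hydroxy-2-(4-hydroxyphenyl)-3,5,6,8-tetramethoxy-4H-chromen-4-one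
Conditions: H2 (1 atm), 10% Pd/C, EtOAc/MeOH, rt
Reagents that add atoms: none
Why: Catalytic hydrogenolysis cleaves both benzyl ethers under neutral conditions at room temperature and atmospheric pressure and should leave the four methyl ethers and the conjugated, tetrasubstituted C2=C3 bond untouched.

## Compound list

1 | 2,3-dimethoxyphenol | COc1cccc(O)c1OC | starting material
2 | 2,3-dimethoxy-1,4-benzoquinone | COC1=C(OC)C(=O)C=CC1=O | intermediate
3 | 2,3-dimethoxybenzene-1,4-diol | COc1c(O)ccc(O)c1OC | intermediate
4 | 4-(benzyloxy)-2,3-dimethoxyphenol | COc1c(O)ccc(OCc2ccccc2)c1OC | intermediate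
5 | 4-(benzyloxy)-6-bromo-2,3-dimethoxyphenol | COc1c(OC)c(OCc2ccccc2)cc(Br)c1O | intermediate
6 | [4-(benzyloxy)-6-bromo-2,3-dimethoxyphenoxy]trimethylsilane | COc1c(OC)c(OCc2ccccc2)cc(Br)c1O[Si](C)(C)C | intermediate
7 | {5-(benzyloxy)-3,4-dimethoxy-2-[(trimethylsilyl)oxy]phenyl}lithium | [Li]c1cc(OCc2ccccc2)c(OC)c(OC)c1O[Si](C)(C)C | intermediate
8 | lithium 4-(benzyloxy)-2,3-dimethoxy-6-(trimethylsilyl)phenoxide | [Li+].COc1c(OC)c(OCc2ccccc2)cc([Si](C)(C)C)c1[O-] | intermediate
9 | 4-(benzyloxy)-2,3-dimethoxy-6-(trimethylsilyl)phenyl trifluoromethanesulfonate | COc1c(OC)c(OCc2ccccc2)cc([Si](C)(C)C)c1OS(=O)(=O)C(F)(F)F | intermediate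
10 | 4-(benzyloxy)benzaldehyde | O=Cc1ccc(OCc2ccccc2)cc1 | starting material
11 | methyl methoxyacetate | COCC(=O)OC | starting material
12 | methyl (Z)-3-[4-(benzyloxy)phenyl]-2-methoxyprop-2-enoate | CO/C(=C\c1ccc(OCc2ccccc2)cc1)C(=O)OC | intermediate
13 | (Z)-3-[4-(benzyloxy)phenyl]-2-methoxyprop-2-enoic acid | CO/C(=C\c1ccc(OCc2ccccc2)cc1)C(=O)O | intermediate
14 | 5-(benzyloxy)-3,4-dimethoxybenzyne (5-(benzyloxy)-1,2-didehydro-3,4-dimethoxybenzene) | COC1=C(OC)C(OCc2ccccc2)=CC#C1 | intermediate
15 | (Z)-1-[4-(benzyloxy)-6-hydroxy-2,3-dimethoxyphenyl]-3-[4-(benzyloxy)phenyl]-2-methoxyprop-2-en-1-one | CO/C(=C\c1ccc(OCc2ccccc2)cc1)C(=O)c1c(O)cc(OCc2ccccc2)c(OC)c1OC | intermediate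
16 | 7-(benzyloxy)-2-[4-(benzyloxy)phenyl]-3,5,6-trimethoxy-4H-chromen-4-one | COc1c(-c2ccc(OCc3ccccc3)cc2)oc2cc(OCc3ccccc3)c(OC)c(OC)c2c1=O | intermediate
17 | 7-(benzyloxy)-2-[4-(benzyloxy)phenyl]-8-bromo-3,5,6-trimethoxy-4H-chromen-4-one | COc1c(-c2ccc(OCc3ccccc3)cc2)oc2c(Br)c(OCc3ccccc3)c(OC)c(OC)c2c1=O | intermediate
18 | 7-(benzyloxy)-2-[4-(benzyloxy)phenyl]-3,5,6,8-tetramethoxy-4H-chromen-4-one | COc1c(-c2ccc(OCc3ccccc3)cc2)oc2c(OC)c(OCc3ccccc3)c(OC)c(OC)c2c1=O | intermediate
19 | 7-hydroxy-2-(4-hydroxyphenyl)-3,5,6,8-tetramethoxy-4H-chromen-4-one | COc1c(O)c(OC)c2oc(-c3ccc(O)cc3)c(OC)c(=O)c2c1OC | target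

## Step count and risk assessment

Total step count: 11. Longest linear sequence: 10 steps (steps 1–5 and 7–11, from 1 to 19); the acid branch (step 6) joins at step 7.

**Step 7 (key step).** The aryl anion formed after carboxylate addition may be diverted before it reaches the carbonyl carbon. It could capture a proton from free acid (simple O-arylation without acyl shift), or add in a conjugate sense to the β-carbon of the unsaturated acyl unit instead of attacking the carbonyl. The electron-rich enol-ether double bond of 13 may also be consumed by the aryne. Fallback: the aryne insertion is run on a saturated acid and the enone is built afterwards. Compound 9 is treated with methoxyacetic acid (COCC(=O)O) and CsF in THF at 125 °C to give 1-[4-(benzyloxy)-6-hydroxy-2,3-dimethoxyphenyl]-2-methoxyethan-1-one F1, in which the same two ring-A bonds have been formed. Claisen–Schmidt condensation of F1 with aldehyde 10 (KOH, EtOH, rt) then returns to the route at 15.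

**Step 10.** Substitution at a carbon flanked by the benzyloxy group and O1 is slow, so reductive loss of bromine and methoxide attack at C2 with opening of the pyranone can overtake it. Fallback: the C8–O bond is made through boron instead of copper. Compound 17 is borylated (B2pin2, PdCl2(dppf), KOAc, dioxane, 90 °C) to 7-(benzyloxy)-2-[4-(benzyloxy)phenyl]-3,5,6-trimethoxy-8-(4,4,5,5-tetramethyl-1,3,2-dioxaborolan-2-yl)-4H-chromen-4-one F2. This is oxidised (NaBO3·4H2O, THF/H2O, rt) to 7-(benzyloxy)-2-[4-(benzyloxy)phenyl]-8-hydroxy-3,5,6-trimethoxy-4H-chromen-4-one F3. O-Methylation (MeI, K2CO3, acetone, reflux) rejoins the route at 18.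

**Step 8.** Hot iodine/DMSO may iodinate the very electron-rich phenol ring and so withdraw the catalyst. The HI formed may hydrolyse the enol ether of the chalcone, or cleave the peri methyl ether once the carbonyl is in place. Fallback: ring closure and oxidation are separated. Compound 15 is cyclised under mild base (NaOAc, EtOH, reflux) by oxa-Michael addition to 7-(benzyloxy)-2-[4-(benzyloxy)phenyl]-3,5,6-trimethoxychroman-4-one F4 (racemic, either C2/C3 diastereomer, both centres being erased next). Dehydrogenation with DDQ (dioxane, reflux) comes back to the route at 16.

**Step 4.** The para-alkoxyphenol may be oxidised by the N-bromo reagent towards the quinone with loss of the benzyl group instead of being substituted, and some substitution ortho to the benzyloxy group cannot be excluded. Fallback: the silicon is introduced by directed ortho-metalation, bypassing the bromide and the retro-Brook sequence.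
- Compound 4 is carbamoylated (isopropyl isocyanate, Et3N cat., CH2Cl2) to 4-(benzyloxy)-2,3-dimethoxyphenyl N-(propan-2-yl)carbamate F5.
- After N-silylation in the flask (Me3SiOTf, TMEDA, Et2O), ortho-lithiation (n-BuLi, TMEDA, −78 °C) and a Me3SiCl quench give 4-(benzyloxy)-2,3-dimethoxy-6-(trimethylsilyl)phenyl N-(propan-2-yl)carbamate F6.
- DBU and Et2NH in MeCN at 40 °C release 4-(benzyloxy)-2,3-dimethoxy-6-(trimethylsilyl)phenol F7, which is triflated in the same flask with PhNTf2, rejoining the route at 9.

## Further compounds

F1 | step 7 | 1-[4-(benzyloxy)-6-hydroxy-2,3-dimethoxyphenyl]-2-methoxyethan-1-one | COCC(=O)c1c(O)cc(OCc2ccccc2)c(OC)c1OC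
F2 | step 10 | 7-(benzyloxy)-2-[4-(benzyloxy)phenyl]-3,5,6-trimethoxy-8-(4,4,5,5-tetramethyl-1,3,2-dioxaborolan-2-yl)-4H-chromen-4-one | COc1c(-c2ccc(OCc3ccccc3)cc2)oc2c(B3OC(C)(C)C(C)(C)O3)c(OCc3ccccc3)c(OC)c(OC)c2c1=O
F3 | step 10 | 7-(benzyloxy)-2-[4-(benzyloxy)phenyl]-8-hydroxy-3,5,6-trimethoxy-4H-chromen-4-one | COc1c(-c2ccc(OCc3ccccc3)cc2)oc2c(O)c(OCc3ccccc3)c(OC)c(OC)c2c1=O
F4 | step 8 | 7-(benzyloxy)-2-[4-(benzyloxy)phenyl]-3,5,6-trimethoxychroman-4-one (racemic, C2/C3 configuration not defined) | COC1C(c2ccc(OCc3ccccc3)cc2)Oc2cc(OCc3ccccc3)c(OC)c(OC)c2C1=O
F5 | step 4 | 4-(benzyloxy)-2,3-dimethoxyphenyl N-(propan-2-yl)carbamate | COc1c(OC)c(OCc2ccccc2)ccc1OC(=O)NC(C)C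
F6 | step 4 | 4-(benzyloxy)-2,3-dimethoxy-6-(trimethylsilyl)phenyl N-(propan-2-yl)carbamate | COc1c(OC)c(OCc2ccccc2)cc([Si](C)(C)C)c1OC(=O)NC(C)C
F7 | step 4 | 4-(benzyloxy)-2,3-dimethoxy-6-(trimethylsilyl)phenol | COc1c(OC)c(OCc2ccccc2)cc([Si](C)(C)C)c1O
A1 | alternative 1 | 2,3-bis(benzyloxy)-4-{6-[4-(benzyloxy)phenyl]-5-methoxy-4-oxo-4H-pyran-3-yl}-4-hydroxycyclobut-2-en-1-one (racemic) | O=C1C(OCc2ccccc2)=C(OCc2ccccc2)C1(O)c1coc(-c2ccc(OCc3ccccc3)cc2)c(OC)c1=O
A2 | alternative 1 | 6,7-bis(benzyloxy)-2-[4-(benzyloxy)phenyl]-5,8-dihydroxy-3-methoxy-4H-chromen-4-one | COc1c(-c2ccc(OCc3ccccc3)cc2)oc2c(O)c(OCc3ccccc3)c(OCc3ccccc3)c(O)c2c1=O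
A3 | alternative 2 | 3-(benzyloxy)-6-iodo-2,4,5-trimethoxyphenol | COc1c(O)c(I)c(OC)c(OC)c1OCc1ccccc1
A4 | alternative 2 | carbon monoxide | [C-]#[O+]
A5 | alternative 2 | 1-(benzyloxy)-4-ethynylbenzene | C#Cc1ccc(OCc2ccccc2)cc1
A6 | alternative 2 | 7-(benzyloxy)-2-[4-(benzyloxy)phenyl]-5,6,8-trimethoxy-4H-chromen-4-one | COc1c(OCc2ccccc2)c(OC)c2oc(-c3ccc(OCc4ccccc4)cc3)cc(=O)c2c1OC
A7 | alternative 3 | methyl 4-{6-[4-(benzyloxy)phenyl]-5-methoxy-4-oxo-4H-pyran-2-yl}-2,4-dimethoxy-3-oxobutanoate (mixture of stereoisomers) | COC(=O)C(OC)C(=O)C(OC)c1cc(=O)c(OC)c(-c2ccc(OCc3ccccc3)cc2)o1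
A8 | alternative 3 | 2-[4-(benzyloxy)phenyl]-5,7-dihydroxy-3,6,8-trimethoxy-4H-chromen-4-one | COc1c(O)c(OC)c2oc(-c3ccc(OCc4ccccc4)cc3)c(OC)c(=O)c2c1O
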